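**Strategy.** Numbering (pseudoguaianolide): ring C1, C5–C10; side chain C2–C4 on C1; lactone C11–C13 on C7/C8; methyls C14 (on C10), C15 (on C5). The cycloheptene ring, whose C5=C6 bond lies between C1 and the lactone-bearing C7–C8 edge, is cut into a C5–C6–C7 and a C8–C9–C10–C1 unit. An open-chain dienyl vinyldiazoacetate, esterified through the C2 carbinol, undergoes Rh2(O2CC7H15)4-catalysed cyclopropanation of C1=C10, then a boat divinylcyclopropane Cope shift: one operation forges C1–C5 and C7–C8, closes the seven-membered ring plus a temporary butenolide, and relays C2 chirality to C1, C7, C8. The ester carbon becomes C15; C9=C10 is hydrogenated; C2 is inverted by a late Mitsunobu angeloylation.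

Key step: step 9

Remark on the chemistry: in the lactone-tethered cyclopropanation the C3–C4 chain on C2 should end up anti to the cyclopropane (allylic 1,3-strain), which is the C2-epimeric relationship to the target. C2 is therefore carried as the (R)-carbinol and inverted in step 16.
Assumption: 4-oxobutyl acetate, malonic acid, (E)-3-methylpent-2-en-4-yn-1-ol, (R)-2-hydroxy-1,2,2-triphenylethyl acetate and angelic acid are purchased.

**Route**

Step 1
Reactants: 1 4-oxobutyl acetate; 2 malonic acid
Product: 3 (E)-6-acetoxyhex-3-enoic acid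
Conditions: piperidinium acetate (cat.), DMSO, 100 °C
Reagents that add atoms: none
Why: Knoevenagel–Doebner condensation with decarboxylative deconjugation should give the β,γ-unsaturated acid, the (E)-geometry being set under thermodynamic control.

Step 2
Reactants: 4 (E)-3-methylpent-2-en-4-yn-1-ol
Product: 5 (E)-3-methylpent-2-en-4-ynal
Conditions: MnO2, CH2Cl2, 23 °C
Reagents that add atoms: none
Why: MnO2 oxidises the allylic alcohol selectively and should leave the alkyne and the (E)-alkene untouched.

Step 3
Reactants: 5 (E)-3-methylpent-2-en-4-ynal; 6 (R)-2-hydroxy-1,2,2-triphenylethyl acetate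
Product: 7 (R)-2-hydroxy-1,2,2-triphenylethyl (3R,4E)-3-hydroxy-5-methylhept-4-en-6-ynoate
Conditions: LiN(iPr)2 (2.1 equiv), THF, −78 to 0 °C; MgBr2·OEt2; then 5, −115 °C
Reagents that add atoms: none
Why: Auxiliary-controlled acetate aldol addition of the doubly deprotonated chiral acetate should set the (R)-carbinol (future C2), the very low temperature keeping addition ahead of proton transfer from the alkyne.

Step 4
Reactants: 7 aldol ester
Product: 8 (3R,4E)-5-methylhept-4-en-6-yne-1,3-diol
Conditions: iBu2AlH (5 equiv), CH2Cl2, −78 to 0 °C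
Reagents that add atoms: none
Why: Reductive cleavage of the ester should release the 1,3-diol and the auxiliary diol without touching the carbinol centre or the enyne.

Step 5
Reactants: 8 diol
Product: 9 (3R,4E)-1-(tert-butyldiphenylsilyloxy)-5-methylhept-4-en-6-yn-3-ol
Conditions: TBDPSCl, imidazole, CH2Cl2, 0 °C
Reagents that add atoms: tert-butyl(chloro)diphenylsilane, CC(C)(C)[Si](Cl)(c1ccccc1)c1ccccc1
Why: The bulky silyl chloride should silylate the primary hydroxyl selectively over the secondary allylic one.

Step 6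
Reactants: 9 enynol silyl ether
Product: 10 (3R,4E,6E)-1-(tert-butyldiphenylsilyloxy)-5-methyl-7-(pinacolboryl)hepta-4,6-dien-3-ol
Conditions: B2pin2, CuCl (5 mol%), Xantphos (5 mol%), NaOtBu (10 mol%), MeOH, THF, 23 °C
Reagents that add atoms: bis(pinacolato)diboron, CC1(C)OB(OC1(C)C)B1OC(C)(C)C(C)(C)O1
Why: Copper-catalysed syn-borylcupration of the terminal alkyne followed by protonation (protoboration) should give the (E)-alkenylboronate with boron on the terminal carbon and tolerate the free hydroxyl.

Step 7
Reactants: 10 dienylboronate alcohol; 3 (E)-6-acetoxyhex-3-enoic acid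
Product: 11 dienyl (E)-6-acetoxyhex-3-enoate
Conditions: DCC, DMAP (cat.), CH2Cl2, 0 to 23 °C
Reagents that add atoms: none
Why: Steglich esterification should acylate the secondary alcohol with retention at C2 under neutral conditions.

Step 8
Reactants: 11 dienyl ester
Product: 12 dienyl (E)-6-acetoxy-2-diazohex-3-enoate
Conditions: p-ABSA, DBU, MeCN, 0 °C
Reagents that add atoms: 4-acetamidobenzenesulfonyl azide, CC(=O)Nc1ccc(cc1)S(=O)(=O)N=[N+]=[N-]
Why: Regitz diazo transfer at the doubly activated (allylic, α-ester) methylene should give the vinyldiazoacetate with the (E)-vinyl group retained.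

Step 9
Reactants: 12 dienyl vinyldiazoacetate
Product: 15 butenolide-fused cycloheptadiene allylic alcohol, via cis-divinylcyclopropane lactone 13 (not isolated), via allylic boronate 14 (not isolated)
Conditions: Rh2(O2CC7H15)4 (1 mol%), CH2Cl2, 40 °C, slow addition; then PhMe, 110 °C; then NaBO3·4H2O, THF/H2O, 23 °C
Reagents that add atoms: sodium perborate, [Na+].[O-]OB=O
Why: Rh2(O2CC7H15)4 turns 12 into a donor/acceptor vinylcarbenoid that cyclopropanates the tethered C1=C10 bond, and the cis-divinylcyclopropane 13 then undergoes a boat [3,3] shift that cleaves C5–C10 and joins C7 to C8, so C1–C5 and C7–C8 of the target are both made in this flask. The closest known reaction type is the intramolecular tandem cyclopropanation/Cope rearrangement of dienyl vinyldiazoacetates, a formal [4+3] cycloaddition. The butenolide closes by carbenoid [2+1] addition through the three-atom ester tether (five-membered, exo with respect to C10), and the seven-membered ring closes by sigmatropic ring expansion of the cyclopropane. C1 is controlled by the (R)-carbinol C2: allylic 1,3-strain with the C10 methyl holds H2 in the alkene plane, so the carbenoid is delivered to the face that leaves the C3 chain anti to the cyclopropane. C7 and C8 are controlled by the (E)-geometry of both vinyl termini in the boat transition state, which places C11, boron and the C1–C2 bond on one face of the new ring. The step needs addition to C1=C10 rather than to the alkenylboronate or C–H bonds, secured by the five-membered tether, and cis vinyl groups, secured by the (E)-C1=C10 geometry; NaBO3 then oxidises the allylic C8–B bond of 14 to the C8–OH of 15 with retention.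

Step 10
Reactants: 15 allylic alcohol
Product: 16 C9,C10-dihydro butenolide alcohol
Conditions: [Ir(cod)(PCy3)(py)]PF6 (5 mol%), H2 (1 atm), CH2Cl2, 0 to 23 °C
Reagents that add atoms: none
Why: Hydroxyl-directed hydrogenation should deliver H2 to the allylic C9=C10 bond from the face of the C8–OH, setting C10 with the methyl α, while the conjugated, more hindered C5=C6 bond should react more slowly.

Step 11
Reactants: 16 butenolide
Product: 17 tetraol (C15, C2, C8 and C12 hydroxyls)
Conditions: iBu2AlH (6 equiv), CH2Cl2, −78 to 0 °C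
Reagents that add atoms: none
Why: 1,2-Reduction of the α-alkylidene lactone should open the tether to the primary allylic C15 alcohol and the C2 carbinol and cleave the C12 acetate in the same operation.

Step 12
Reactants: 17 tetraol
Product: 18 primary allylic chloride
Conditions: NCS, Me2S, CH2Cl2, −20 to 0 °C
Reagents that add atoms: N-chlorosuccinimide, O=C1CCC(=O)N1Cl
Why: Corey–Kim chlorination should convert only the allylic hydroxyl into the chloride, the saturated alkoxysulfonium salts reverting to alcohols on work-up.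

Step 13
Reactants: 18 allylic chloride
Product: 19 triol with the C15 methyl group
Conditions: LiBHEt3 (excess), THF, 0 °C
Reagents that add atoms: none
Why: Direct SN2 hydride displacement at the primary allylic chloride should give the C15 methyl group with the C5=C6 bond kept in place.

Step 14
Reactants: 19 triol
Product: 20 cis-fused γ-lactone with free C2 hydroxyl
Conditions: TEMPO (cat.), PhI(OAc)2, CH2Cl2, 23 °C
Reagents that add atoms: none
Why: Oxoammonium oxidation should take only the primary C12 alcohol to the aldehyde, which closes onto the cis C8–OH as a lactol and is oxidised on to the lactone, leaving the secondary C2–OH untouched.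

Step 15
Reactants: 20 lactone
Product: 23 α-methylene lactone alcohol, via Mannich base 21 (not isolated), via trimethylammonium iodide 22 (not isolated)
Conditions: LiN(iPr)2 (2.5 equiv), THF, −78 °C; CH2=NMe2+ I−, −78 to 23 °C; MeI, MeOH; aq. NaHCO3, CH2Cl2
Reagents that add atoms: Eschenmoser's salt, C=[N+](C)C.[I-]
Why: Mannich reaction of the lactone enolate followed by quaternisation and E1cB elimination should install the C11=C13 exocyclic methylene, the new C11 centre (either epimer) being destroyed in the elimination.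

Step 16
Reactants: 23 α-methylene lactone alcohol; 24 angelic acid
Product: 25 C2 angelate with the C4 silyl ether
Conditions: PPh3, DIAD, PhMe, 0 to 23 °C
Reagents that add atoms: none
Why: Mitsunobu esterification should displace the activated C2 oxygen by the carboxylate with SN2 inversion, turning the (R)-carbinol into the (S)-angelate without acyl activation that could isomerise the (Z)-alkene.

Step 17
Reactants: 25 angelate silyl ether
Product: 26 C4 primary alcohol
Conditions: HF·pyridine, pyridine, THF, 0 to 23 °C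
Reagents that add atoms: none
Why: Buffered fluoride desilylation should free the primary hydroxyl under weakly acidic conditions that spare the α-methylene lactone and disfavour acyl migration.

Step 18
Reactants: 26 primary alcohol
Product: 27 CNP0163960.1
Conditions: Ac2O, pyridine, DMAP (cat.), CH2Cl2, 0 °C
Reagents that add atoms: acetic anhydride, CC(=O)OC(C)=O
Why: Standard acetylation of the remaining primary hydroxyl should complete the target without affecting the other esters.

**Compound list**

1 | 4-oxobutyl acetate | CC(=O)OCCCC=O | starting material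
2 | malonic acid | OC(=O)CC(=O)O | starting material
3 | (E)-6-acetoxyhex-3-enoic acid | CC(=O)OCC/C=C/CC(=O)O | intermediate
4 | (E)-3-methylpent-2-en-4-yn-1-ol | C#C/C(C)=C/CO | starting material
5 | (E)-3-methylpent-2-en-4-ynal | C#C/C(C)=C/C=O | intermediate
6 | (R)-2-hydroxy-1,2,2-triphenylethyl acetate | CC(=O)O[C@H](c1ccccc1)C(O)(c1ccccc1)c1ccccc1 | starting material
7 | (R)-2-hydroxy-1,2,2-triphenylethyl (3R,4E)-3-hydroxy-5-methylhept-4-en-6-ynoate | C#C/C(C)=C/[C@H](O)CC(=O)O[C@H](c1ccccc1)C(O)(c1ccccc1)c1ccccc1 | intermediate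
8 | (3R,4E)-5-methylhept-4-en-6-yne-1,3-diol | C#C/C(C)=C/[C@H](O)CCO | intermediate
9 | (3R,4E)-1-(tert-butyldiphenylsilyloxy)-5-methylhept-4-en-6-yn-3-ol | C#C/C(C)=C/[C@H](O)CCO[Si](c1ccccc1)(c1ccccc1)C(C)(C)C | intermediate
10 | (3R,4E,6E)-1-(tert-butyldiphenylsilyloxy)-5-methyl-7-(4,4,5,5-tetramethyl-1,3,2-dioxaborolan-2-yl)hepta-4,6-dien-3-ol | O[C@H](CCO[Si](c1ccccc1)(c1ccccc1)C(C)(C)C)/C=C(C)/C=C/B1OC(C)(C)C(C)(C)O1 | intermediate
11 | ester of 10 (at its C3 oxygen, R) with (E)-6-acetoxyhex-3-enoic acid | CC(=O)OCC/C=C/CC(=O)O[C@H](CCO[Si](c1ccccc1)(c1ccccc1)C(C)(C)C)/C=C(C)/C=C/B1OC(C)(C)C(C)(C)O1 | intermediate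
12 | the corresponding (E)-6-acetoxy-2-diazohex-3-enoate (vinyldiazoacetate) | CC(=O)OCC/C=C/C(=[N+]=[N-])C(=O)O[C@H](CCO[Si](c1ccccc1)(c1ccccc1)C(C)(C)C)/C=C(C)/C=C/B1OC(C)(C)C(C)(C)O1 | intermediate
13 | 3-oxabicyclo[3.1.0]hexan-2-one: C1 (future C5) carries the (E)-4-acetoxybut-1-enyl group; C6 (future C10) carries methyl and the (E)-2-(pinacolboryl)vinyl group cis to that alkenyl group; C4 (future C2, R) carries the 2-(TBDPS-oxy)ethyl group anti to the cyclopropane | O=C1O[C@H](CCO[Si](c2ccccc2)(c2ccccc2)C(C)(C)C)[C@@H]2[C@@]1(/C=C/CCOC(C)=O)[C@@]2(C)/C=C/B1OC(C)(C)C(C)(C)O1 | intermediate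
14 | 7-(2-acetoxyethyl)-4-methyl-6-(pinacolboryl)-3-[2-(TBDPS-oxy)ethyl]-3,3a,6,7-tetrahydro-1H-cyclohepta[c]furan-1-one; C1, C7, C8 as in 27 (boron on C8), C2 (R) | O=C1O[C@H](CCO[Si](c2ccccc2)(c2ccccc2)C(C)(C)C)[C@@H]2C1=C[C@H](CCOC(C)=O)[C@H](B1OC(C)(C)C(C)(C)O1)C=C2C | intermediate
15 | 7-(2-acetoxyethyl)-6-hydroxy-4-methyl-3-[2-(TBDPS-oxy)ethyl]-3,3a,6,7-tetrahydro-1H-cyclohepta[c]furan-1-one; C1, C7, C8 as in 27, C2 (R) | O=C1O[C@H](CCO[Si](c2ccccc2)(c2ccccc2)C(C)(C)C)[C@@H]2C1=C[C@H](CCOC(C)=O)[C@H](O)C=C2C | intermediate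
16 | 4,5-dihydro derivative of 15 (3,3a,4,5,6,7-hexahydro); C1, C7, C8, C10 as in 27, C2 (R) | O=C1O[C@H](CCO[Si](c2ccccc2)(c2ccccc2)C(C)(C)C)[C@@H]2C1=C[C@H](CCOC(C)=O)[C@H](O)C[C@H]2C | intermediate
17 | cyclohept-5-ene tetraol (target numbering): C5–CH2OH, C7–CH2CH2OH, C8–OH, C10–CH3, C1–CH(OH)CH2CH2OTBDPS with C2 (R) | OCC1=C[C@H](CCO)[C@H](O)C[C@@H](C)[C@@H]1[C@H](O)CCO[Si](c1ccccc1)(c1ccccc1)C(C)(C)C | intermediate
18 | C15 allylic chloride of 17 | ClCC1=C[C@H](CCO)[C@H](O)C[C@@H](C)[C@@H]1[C@H](O)CCO[Si](c1ccccc1)(c1ccccc1)C(C)(C)C | intermediate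
19 | triol with C15 methyl (C12–OH, C8–OH, C2–OH) | CC1=C[C@H](CCO)[C@H](O)C[C@@H](C)[C@@H]1[C@H](O)CCO[Si](c1ccccc1)(c1ccccc1)C(C)(C)C | intermediate
20 | cis-fused 12,8-lactone (no C13 yet) with (R)-C2–OH and C4–OTBDPS | C1C(=O)O[C@@H]2C[C@@H](C)[C@H]([C@@H](CCO[Si](c3ccccc3)(c3ccccc3)C(C)(C)C)O)C(C)=C[C@H]12 | intermediate
21 | C11 dimethylaminomethyl lactone (C11 either epimer, left unspecified) | CN(C)CC1C(=O)O[C@@H]2C[C@@H](C)[C@H]([C@@H](CCO[Si](c3ccccc3)(c3ccccc3)C(C)(C)C)O)C(C)=C[C@H]12 | intermediate
22 | C11 trimethylammoniomethyl lactone iodide | C[N+](C)(C)CC1C(=O)O[C@@H]2C[C@@H](C)[C@H]([C@@H](CCO[Si](c3ccccc3)(c3ccccc3)C(C)(C)C)O)C(C)=C[C@H]12.[I-] | intermediate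
23 | α-methylene lactone with (R)-C2–OH and C4–OTBDPS | C=C1C(=O)O[C@@H]2C[C@@H](C)[C@H]([C@@H](CCO[Si](c3ccccc3)(c3ccccc3)C(C)(C)C)O)C(C)=C[C@H]12 | intermediate
24 | angelic acid, (Z)-2-methylbut-2-enoic acid | C/C=C(/C)C(=O)O | starting material
25 | (S)-C2 angelate with C4–OTBDPS | C=C1C(=O)O[C@@H]2C[C@@H](C)[C@H]([C@H](CCO[Si](c3ccccc3)(c3ccccc3)C(C)(C)C)OC(=O)/C(C)=C\C)C(C)=C[C@H]12 | intermediate
26 | (S)-C2 angelate with free C4–OH | C=C1C(=O)O[C@@H]2C[C@@H](C)[C@H]([C@H](CCO)OC(=O)/C(C)=C\C)C(C)=C[C@H]12 | intermediate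
27 | CNP0163960.1, (1S,2S,7R,8R,10R) in the numbering above | C=C1C(=O)O[C@@H]2C[C@@H](C)[C@H]([C@H](CCOC(C)=O)OC(=O)/C(C)=C\C)C(C)=C[C@H]12 | target

**Step count and risks**

Total step count: 18. Longest linear sequence: 17 steps (steps 2 to 18, from 4); step 1 is the only branch.

Steps most likely to fail:

Step 9. The vinyldiazo group may cyclise to a pyrazole before the carbenoid forms, C–H insertion may compete, the carbenoid may add with poor facial selectivity, or the Cope shift may be slow in the fused system. Fallback without metal: starting from 12, the diazo group is allowed to add thermally across C1=C10 (benzene, 50 °C, dark; intramolecular 1,3-dipolar cycloaddition) to give the bicyclic 1-pyrazoline F1. Irradiation (350 nm, −20 °C) extrudes dinitrogen to give cyclopropane 13, which is heated and oxidised as in step 9, and the route is rejoined at 15.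

Step 10. The iridium hydride may also saturate the conjugated C5=C6 bond or isomerise the allylic alcohol to the ketone. Fallback: from 15, Dess–Martin periodinane gives the C8 enone F2. A ligand-controlled copper hydride 1,4-reduction (Cu(OAc)2, the DTBM-SEGPHOS enantiomer that delivers hydride to the β-face of C10, polymethylhydrosiloxane, tBuOH, PhMe) gives the saturated ketone F3. K[HB(sBu)3] at −78 °C then attacks C8 from the α-face, and the route is rejoined at 16.

Step 16. Substitution at the hindered C2 may be slow, elimination may compete, and the angelate may isomerise to the tiglate. Fallback by oxidation and reduction: from 23, Dess–Martin periodinane gives the C2 ketone F4. (R)-CBS reduction with catecholborane (PhMe, −78 °C, chosen to spare the α-methylene lactone) gives the (S)-alcohol F5. Yamaguchi esterification with 24 (2,4,6-trichlorobenzoyl chloride, Et3N; DMAP, PhMe) proceeds with retention and rejoins the route at 25.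

Further compounds

F1 | step 9 | bicyclic 1-pyrazoline from intramolecular addition of the diazo group of 12 across C1=C10 (N=N bridge between future C5 and C10) | O=C1O[C@H](CCO[Si](c2ccccc2)(c2ccccc2)C(C)(C)C)[C@@H]2[C@@]1(/C=C/CCOC(C)=O)N=N[C@@]2(C)/C=C/B1OC(C)(C)C(C)(C)O1
F2 | step 10 | C8 enone from oxidation of 15 | O=C1O[C@H](CCO[Si](c2ccccc2)(c2ccccc2)C(C)(C)C)[C@@H]2C1=C[C@H](CCOC(C)=O)C(=O)C=C2C
F3 | step 10 | C8 ketone with C10 configured as in 27 | O=C1O[C@H](CCO[Si](c2ccccc2)(c2ccccc2)C(C)(C)C)[C@@H]2C1=C[C@H](CCOC(C)=O)C(=O)C[C@H]2C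
F4 | step 16 | C2 ketone from oxidation of 23 | C=C1C(=O)O[C@@H]2C[C@@H](C)[C@H](C(=O)CCO[Si](c3ccccc3)(c3ccccc3)C(C)(C)C)C(C)=C[C@H]12
F5 | step 16 | (S)-C2 alcohol, C2 epimer of 23 | C=C1C(=O)O[C@@H]2C[C@@H](C)[C@H]([C@H](CCO[Si](c3ccccc3)(c3ccccc3)C(C)(C)C)O)C(C)=C[C@H]12
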